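Ring B is opened by a Dötz benzannulation. The step exploits the substitution pattern of ring B: the C2 hydroxyl stands para to the C5 methoxyl, with C4 (methyl) and C3 (H) on one flank and C1 (aroyl carbon) and C6 (acetoxymethyl) on the other. C5 is therefore a methoxycarbene carbon, C4–C3 an isopropenyl group, C2 a CO ligand and C1–C6 an internal alkyne. One operation forms C5–C6, C1–C2 and C2–C3 and delivers the pentasubstituted arene. Its precursors are pentacarbonyl[methoxy(isopropenyl)carbene]chromium and a 4-acetoxybut-2-yne that carries ring A at a silyl-protected carbinol. Desilylation and carbinol oxidation finish the benzophenone.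

Key step: step 5

Remark: the target has no stereocenter, so the carbinol carbon made in step 1 is carried as the racemate until step 7 turns it into the carbonyl carbon.

Step 1
Reactants: 1 2,6-dimethoxybenzaldehyde; 2 propargyl alcohol
Product: 4 racemic 1-(2,6-dimethoxyphenyl)but-2-yne-1,4-diol, via dimagnesiated propargyl alcohol 3 (not isolated)
Conditions: 2, EtMgBr (2.1 equiv), THF, 0 to 45 °C; then 1, THF, 0 °C to rt; H2O quench
Reagents that add atoms: none
Why: Acetylide 1,2-addition to an aldehyde: two equivalents of EtMgBr turn propargyl alcohol into its C,O-dimagnesium derivative 3, whose alkynyl carbon adds to the hindered but non-enolizable aldehyde, and the new carbinol center forms without control, which is harmless because it is oxidized away in step 7.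

Step 2
Reactants: 4 racemic 1-(2,6-dimethoxyphenyl)but-2-yne-1,4-diol
Product: 5 racemic 4-(2,6-dimethoxyphenyl)-4-hydroxybut-2-yn-1-yl acetate
Conditions: AcCl (1.05 equiv), 2,4,6-collidine, CH2Cl2, −78 °C
Reagents that add atoms: acetyl chloride, CC(Cl)=O
Why: Kinetically selective O-acylation of a primary hydroxyl (acyl chloride with a hindered pyridine base at low temperature): the secondary hydroxyl is shielded by the 2,6-dimethoxyphenyl ring, and the rigid alkyne spacer rules out later acetyl migration between the two oxygens.

Step 3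
Reactants: 5 racemic 4-(2,6-dimethoxyphenyl)-4-hydroxybut-2-yn-1-yl acetate
Product: 6 racemic 4-(tert-butyldimethylsilyloxy)-4-(2,6-dimethoxyphenyl)but-2-yn-1-yl acetate
Conditions: TBSOTf, 2,6-lutidine, CH2Cl2, −78 to 0 °C
Reagents that add atoms: tert-butyldimethylsilyl triflate, CC(C)(C)[Si](C)(C)OS(=O)(=O)C(F)(F)F
Why: Silyl ether formation with a silyl triflate and 2,6-lutidine silylates even congested secondary alcohols without acid, so the ionizable benzylic propargylic C–O bond and the acetate stay intact and the stereocenter is untouched.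

Step 4
Reactants: 7 2-bromopropene; 8 chromium hexacarbonyl Cr(CO)6
Product: 11 pentacarbonyl[methoxy(prop-1-en-2-yl)carbene]chromium, via isopropenyllithium 9 (not isolated), via lithium acylchromate 10 (not isolated)
Conditions: 7, t-BuLi (2 equiv), Et2O, −78 °C; Cr(CO)6, Et2O, −78 °C to rt; MeOTf, CH2Cl2, 0 °C to rt
Reagents that add atoms: methyl triflate, COS(=O)(=O)C(F)(F)F
Why: Fischer carbene synthesis: bromine–lithium exchange gives isopropenyllithium 9, which adds to a CO ligand of Cr(CO)6 to give acylchromate 10, and the hard electrophile MeOTf methylates its oxygen to give the zerovalent chromium methoxycarbene complex.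

Step 5
Reactants: 6 racemic 4-(tert-butyldimethylsilyloxy)-4-(2,6-dimethoxyphenyl)but-2-yn-1-yl acetate; 11 pentacarbonyl[methoxy(prop-1-en-2-yl)carbene]chromium
Product: 14 racemic [3-(tert-butyldimethylsilyloxy)-2-[(tert-butyldimethylsilyloxy)(2,6-dimethoxyphenyl)methyl]-6-methoxy-5-methylphenyl]methyl acetate, via phenol Cr(CO)3 complex 12 (not isolated), via aryl silyl ether Cr(CO)3 complex 13 (not isolated)
Conditions: 11 (1.5 equiv), TBSCl (3 equiv), i-Pr2NEt (3 equiv), CH2Cl2, 55 °C, Ar, sealed flask; then air, visible light, MeCN, rt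
Reagents that add atoms: tert-butyldimethylsilyl chloride, CC(C)(C)[Si](C)(C)Cl
Why: Dötz benzannulation: thermal loss of one CO from 11 lets the alkyne insert into the chromium–carbene bond (C5–C6), CO insertion (C1–C2) gives a chromium-bound dienylketene, and 6π electrocyclization onto the isopropenyl CH2 (C2–C3) followed by tautomerization gives the phenol as its Cr(CO)3 complex 12. The closest known reaction type is the benzannulation of alkenyl(methoxy)carbene chromium complexes with propargylic ethers run with TBSCl and an amine, which caps the new phenol as 13 so that the ortho benzhydrylic silyloxy group cannot be expelled through an ortho-quinone methide and the arene is not oxidized when air and light strip the metal. Ring B is the only ring closed, by 6π electrocyclic closure of the ketene. No stereocenter of the target is set; the carbinol center stays racemic and the planar chirality of 12 and 13 vanishes on demetalation. The step needs the larger alkyne substituent next to the CO-derived carbon, and this is secured because the alpha-branched aryl(silyloxy)methyl group is far bulkier than the primary acetoxymethyl group, so the former should end at C1 beside the oxygen and the latter at C6 beside the methoxyl.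

Step 6
Reactants: 14 racemic [3-(tert-butyldimethylsilyloxy)-2-[(tert-butyldimethylsilyloxy)(2,6-dimethoxyphenyl)methyl]-6-methoxy-5-methylphenyl]methyl acetate
Product: 16 racemic [2-[(2,6-dimethoxyphenyl)(hydroxy)methyl]-3-hydroxy-6-methoxy-5-methylphenyl]methyl acetate, via carbinol silyl ether phenol 15 (not isolated)
Conditions: TBAF (3 equiv), AcOH (3 equiv), THF, 0 to 40 °C
Reagents that add atoms: none
Why: Fluoride-induced silyl ether cleavage, in which the aryl ether should fall first (phenol 15) and the hindered carbinol ether second, while acetic acid keeps phenoxide and alkoxide protonated so that the neighbouring acetate neither migrates to the carbinol oxygen nor is displaced to a phthalan; any 15 left uncapped in step 5 converges here.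

Step 7
Reactants: 16 racemic [2-[(2,6-dimethoxyphenyl)(hydroxy)methyl]-3-hydroxy-6-methoxy-5-methylphenyl]methyl acetate
Product: 17 Preacredinone A
Conditions: activated MnO2 (excess), CH2Cl2, rt
Reagents that add atoms: none
Why: Heterogeneous MnO2 oxidation of a doubly benzylic alcohol under neutral conditions should spare the acetate, the aryl ethers and the phenol, erase the only stereocenter and give a ketone stabilized by a hydrogen bond from the C2 hydroxyl.

Compound list
1 | 2,6-dimethoxybenzaldehyde | COc1cccc(OC)c1C=O | starting material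
2 | propargyl alcohol (prop-2-yn-1-ol) | C#CCO | starting material
3 | dimagnesiated propargyl alcohol, BrMgC≡CCH2OMgBr | Br[Mg]C#CCO[Mg]Br | intermediate
4 | racemic 1-(2,6-dimethoxyphenyl)but-2-yne-1,4-diol | COc1cccc(OC)c1C(O)C#CCO | intermediate
5 | racemic 4-(2,6-dimethoxyphenyl)-4-hydroxybut-2-yn-1-yl acetate | COc1cccc(OC)c1C(O)C#CCOC(C)=O | intermediate
6 | racemic 4-(tert-butyldimethylsilyloxy)-4-(2,6-dimethoxyphenyl)but-2-yn-1-yl acetate | COc1cccc(OC)c1C(O[Si](C)(C)C(C)(C)C)C#CCOC(C)=O | intermediate
7 | 2-bromopropene | C=C(C)Br | starting material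
8 | chromium hexacarbonyl Cr(CO)6 (zerovalent chromium) | O=C=[Cr](=C=O)(=C=O)(=C=O)(=C=O)=C=O | starting material
9 | isopropenyllithium (prop-1-en-2-yllithium) | [Li]C(C)=C | intermediate
10 | lithium acylchromate Li[(CO)5Cr=C(O)C(CH3)=CH2] | [Li+].[O-]C(C(C)=C)=[Cr](=C=O)(=C=O)(=C=O)(=C=O)=C=O | intermediate
11 | pentacarbonyl[methoxy(prop-1-en-2-yl)carbene]chromium, (CO)5Cr=C(OCH3)C(CH3)=CH2 (zerovalent chromium) | COC(C(C)=C)=[Cr](=C=O)(=C=O)(=C=O)(=C=O)=C=O | intermediate
12 | Cr(CO)3 complex of phenol 15, η6 on ring B, racemic diastereomer mixture (arene and Cr(CO)3 written as two dot-joined parts) | COc1cccc(OC)c1C(O[Si](C)(C)C(C)(C)C)c1c(O)cc(C)c(OC)c1COC(C)=O.O=C=[Cr](=C=O)=C=O | intermediate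
13 | Cr(CO)3 complex of aryl silyl ether 14, η6 on ring B, racemic diastereomer mixture (arene and Cr(CO)3 written as two dot-joined parts) | COc1cccc(OC)c1C(O[Si](C)(C)C(C)(C)C)c1c(O[Si](C)(C)C(C)(C)C)cc(C)c(OC)c1COC(C)=O.O=C=[Cr](=C=O)=C=O | intermediate
14 | racemic [3-(tert-butyldimethylsilyloxy)-2-[(tert-butyldimethylsilyloxy)(2,6-dimethoxyphenyl)methyl]-6-methoxy-5-methylphenyl]methyl acetate | COc1cccc(OC)c1C(O[Si](C)(C)C(C)(C)C)c1c(O[Si](C)(C)C(C)(C)C)cc(C)c(OC)c1COC(C)=O | intermediate
15 | racemic [2-[(tert-butyldimethylsilyloxy)(2,6-dimethoxyphenyl)methyl]-3-hydroxy-6-methoxy-5-methylphenyl]methyl acetate | COc1cccc(OC)c1C(O[Si](C)(C)C(C)(C)C)c1c(O)cc(C)c(OC)c1COC(C)=O | intermediate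
16 | racemic [2-[(2,6-dimethoxyphenyl)(hydroxy)methyl]-3-hydroxy-6-methoxy-5-methylphenyl]methyl acetate | COc1cccc(OC)c1C(O)c1c(O)cc(C)c(OC)c1COC(C)=O | intermediate
17 | Preacredinone A, [2-(2,6-dimethoxybenzoyl)-3-hydroxy-6-methoxy-5-methylphenyl]methyl acetate | COc1cccc(OC)c1C(=O)c1c(O)cc(C)c(OC)c1COC(C)=O | target

Total step count: 7
Longest linear sequence: 6 steps (steps 1, 2, 3, 5, 6, 7); step 4 is the convergent branch.

Steps most likely to fail

1. Step 5. The congested internal alkyne may insert into the chromium–carbene bond too slowly, or with eroded orientation, so that the thermally labile complex 11 decomposes before ring B closes. The fallback sets out from 11 and returns at 16, bringing ring A in only after the benzannulation. Commercial 3,3-diethoxyprop-1-yne is deprotonated with EtMgBr to (3,3-diethoxyprop-1-yn-1-yl)magnesium bromide F1, which with paraformaldehyde in THF should give 4,4-diethoxybut-2-yn-1-ol F2. Ac2O and pyridine convert it into 4,4-diethoxybut-2-yn-1-yl acetate F3. This much smaller alkyne still has its branched end at the acetal carbon. Heated with 11 (THF, 50 °C) it should give the Cr(CO)3 complex of the acetal phenol F4, which air demetalates to [2-(diethoxymethyl)-3-hydroxy-6-methoxy-5-methylphenyl]methyl acetate F5. PPTS in wet acetone frees (2-formyl-3-hydroxy-6-methoxy-5-methylphenyl)methyl acetate F6. Two equivalents of 2,6-dimethoxyphenylmagnesium bromide F7 (from 2-bromo-1,3-dimethoxybenzene and Mg) are then added in THF at −78 °C. The first is consumed by the phenol and the second should add to the chelated aldehyde faster than to the acetate, giving carbinol 16.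

2. Step 6. The congested benzhydrylic silyl ether may resist buffered fluoride, and under forcing the freed carbinol oxygen may take the acetyl group from the neighbouring CH2OAc, close a phthalan or ionize. The fallback sets out from 5 and returns at 16; it changes the protecting-group plan so that the carbinol is unveiled under the mildest conditions. TESOTf and 2,6-lutidine convert 5 into racemic 4-(2,6-dimethoxyphenyl)-4-(triethylsilyloxy)but-2-yn-1-yl acetate F8. Benzannulation with 11 under the conditions of step 5 should pass through the phenol Cr(CO)3 complex F9 and the aryl silyl ether Cr(CO)3 complex F10 to racemic [3-(tert-butyldimethylsilyloxy)-2-[(2,6-dimethoxyphenyl)(triethylsilyloxy)methyl]-6-methoxy-5-methylphenyl]methyl acetate F11. TBAF/AcOH in THF at 0 °C should then remove both silyl groups quickly, before acetyl transfer can compete, and give 16.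

3. Step 7. Hydrogen abstraction at the tetra-ortho-substituted carbinol may be slow, leaving the oxidant time to attack the free para-methoxyphenol ring (quinone formation). The fallback sets out from 16 and returns at 17; the phenol is masked before an oxidation that does not rely on benzylic hydrogen abstraction. TBSCl and imidazole in DMF at 0 °C should silylate only the phenol and give racemic [3-(tert-butyldimethylsilyloxy)-2-[(2,6-dimethoxyphenyl)(hydroxy)methyl]-6-methoxy-5-methylphenyl]methyl acetate F12. Dess–Martin periodinane with NaHCO3 in CH2Cl2 should give [3-(tert-butyldimethylsilyloxy)-2-(2,6-dimethoxybenzoyl)-6-methoxy-5-methylphenyl]methyl acetate F13. TBAF/AcOH in THF at 0 °C then frees the phenol to give 17.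

Further compounds
F1 | step 5 | (3,3-diethoxyprop-1-yn-1-yl)magnesium bromide | CCOC(OCC)C#C[Mg]Br
F2 | step 5 | 4,4-diethoxybut-2-yn-1-ol | CCOC(OCC)C#CCO
F3 | step 5 | 4,4-diethoxybut-2-yn-1-yl acetate | CCOC(OCC)C#CCOC(C)=O
F4 | step 5 | Cr(CO)3 complex of acetal phenol F5, η6 on ring B (two dot-joined parts) | CCOC(OCC)c1c(O)cc(C)c(OC)c1COC(C)=O.O=C=[Cr](=C=O)=C=O
F5 | step 5 | [2-(diethoxymethyl)-3-hydroxy-6-methoxy-5-methylphenyl]methyl acetate | CCOC(OCC)c1c(O)cc(C)c(OC)c1COC(C)=O
F6 | step 5 | (2-formyl-3-hydroxy-6-methoxy-5-methylphenyl)methyl acetate | CC(=O)OCc1c(C=O)c(O)cc(C)c1OC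
F7 | step 5 | 2,6-dimethoxyphenylmagnesium bromide | COc1cccc(OC)c1[Mg]Br
F8 | step 6 | racemic 4-(2,6-dimethoxyphenyl)-4-(triethylsilyloxy)but-2-yn-1-yl acetate | CC[Si](CC)(CC)OC(C#CCOC(C)=O)c1c(OC)cccc1OC
F9 | step 6 | Cr(CO)3 complex of the phenol bearing the triethylsilyl carbinol ether, η6 on ring B (two dot-joined parts) | COc1cccc(OC)c1C(O[Si](CC)(CC)CC)c1c(O)cc(C)c(OC)c1COC(C)=O.O=C=[Cr](=C=O)=C=O
F10 | step 6 | Cr(CO)3 complex of F11, η6 on ring B (two dot-joined parts) | COc1cccc(OC)c1C(O[Si](CC)(CC)CC)c1c(O[Si](C)(C)C(C)(C)C)cc(C)c(OC)c1COC(C)=O.O=C=[Cr](=C=O)=C=O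
F11 | step 6 | racemic [3-(tert-butyldimethylsilyloxy)-2-[(2,6-dimethoxyphenyl)(triethylsilyloxy)methyl]-6-methoxy-5-methylphenyl]methyl acetate | COc1cccc(OC)c1C(O[Si](CC)(CC)CC)c1c(O[Si](C)(C)C(C)(C)C)cc(C)c(OC)c1COC(C)=O
F12 | step 7 | racemic [3-(tert-butyldimethylsilyloxy)-2-[(2,6-dimethoxyphenyl)(hydroxy)methyl]-6-methoxy-5-methylphenyl]methyl acetate | COc1cccc(OC)c1C(O)c1c(O[Si](C)(C)C(C)(C)C)cc(C)c(OC)c1COC(C)=O
F13 | step 7 | [3-(tert-butyldimethylsilyloxy)-2-(2,6-dimethoxybenzoyl)-6-methoxy-5-methylphenyl]methyl acetate | COc1cccc(OC)c1C(=O)c1c(O[Si](C)(C)C(C)(C)C)cc(C)c(OC)c1COC(C)=O
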